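Ring A carries oxygen on the alternate carbons C5, C7 and C8a, so it is a phloroglucinol (a folded poly-β-carbonyl chain) with one extra methoxy on C6. Ring C (O1, C2, C3–OH, C4=O, C4a, C8a) is the 3-hydroxy-4-pyranone of kojic acid.
Key disconnection C4a–C5: ring A is unfolded to a C8–C7–C6–C5 methoxy keto ester chain on C8a of the intact pyranone. It is closed by an intramolecular Claisen condensation followed by aromatisation.
The chain grows from the pyranone methyl group (C8): C7–C8 by acylation with methyl methoxyacetate, C5–C6 by carboxylation of the derived dianion.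
C2–C1' comes from a Suzuki coupling of a kojic-acid-derived 2-bromo-3-benzyloxy-6-methyl-4-pyranone. The C3' side chain and its (S) centre come from (R)-Roche ester by B-alkyl Suzuki coupling on 4-bromo-2-iodoanisole.
Ring order: rings C and B are bought and joined, ring A is formed last. The end game is 7-O-benzylation, 5-O-methylation and hydrogenolysis.
Key step: step 13

Remarks: Ar = 3-[(3S)-4-(benzyloxy)-3-methylbutyl]-4-methoxyphenyl. Flavone numbering (O1, C2 … C8a) is used for the atoms even before ring A exists.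
The ester carbon of 1 becomes the chain CH2 and its CH2OH stays the terminal CH2OH. This is why the (R) ester leads to the (S) side chain.
Assumption: 19 and 20 are handled as mixtures of keto/enol tautomers and of epimers at the labile C6 carbon, which becomes sp2 in step 13.

Step 1
Reactants: 1 methyl (R)-3-hydroxy-2-methylpropanoate
Product: 2 methyl (R)-3-(benzyloxy)-2-methylpropanoate
Conditions: BnOC(=NH)CCl3 (1.2 equiv), TfOH (cat.), CH2Cl2/cyclohexane, 0 °C to rt
Reagents that add atoms: benzyl 2,2,2-trichloroacetimidate, N=C(OCc1ccccc1)C(Cl)(Cl)Cl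
Why: Acid-catalysed O-benzylation with the trichloroacetimidate needs no base, so the α-stereocentre of the chiral-pool ester is not epimerised and the β-hydroxy ester does not eliminate.

Step 2
Reactants: 2 methyl (R)-3-(benzyloxy)-2-methylpropanoate
Product: 3 (R)-3-(benzyloxy)-2-methylpropanal
Conditions: iBu2AlH (1.05 equiv), CH2Cl2, −78 °C; MeOH, then aq potassium sodium tartrate
Reagents that add atoms: none
Why: Partial ester reduction with iBu2AlH delivers hydride only once at −78 °C because collapse to the aldehyde waits for the work-up, and crude 3 is used at once so that the α-methyl centre keeps its configuration.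

Step 3
Reactants: 3 (R)-3-(benzyloxy)-2-methylpropanal
Product: 4 (S)-{[(2-methylbut-3-en-1-yl)oxy]methyl}benzene
Conditions: Ph3PCH3Br (1.3 equiv), n-BuLi (1.25 equiv), THF, 0 °C; then 3, −78 °C to rt
Reagents that add atoms: methyltriphenylphosphonium bromide, C[P+](c1ccccc1)(c1ccccc1)c1ccccc1.[Br-]
Why: Wittig methylenation with the non-stabilised ylide, made with less base than phosphonium salt so that no free base remains, should outrun enolisation of the aldehyde; the descriptor changes to (S) only through the priority rules.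

Step 4
Reactants: 4 (S)-{[(2-methylbut-3-en-1-yl)oxy]methyl}benzene; 5 4-bromo-2-iodo-1-methoxybenzene
Product: 7 4-bromo-2-[(3S)-4-(benzyloxy)-3-methylbutyl]-1-methoxybenzene, via B-alkyl-9-BBN adduct 6 (not isolated)
Conditions: 9-BBN-H (1.05 equiv), THF, 0 °C to rt; then 5 (1.0 equiv), PdCl2(dppf) (3 mol %), 3 M aq NaOH, THF/DMF, rt to 40 °C
Reagents that add atoms: 9-borabicyclo[3.3.1]nonane, B1C2CCCC1CCC2 (its boron is carried in 6 only)
Why: Anti-Markovnikov hydroboration followed by B-alkyl Suzuki–Miyaura coupling, in which zerovalent palladium inserts far faster into the carbon–iodine than into the carbon–bromine bond, so one equivalent of borane at mild temperature alkylates only the position ortho to the methoxy group and leaves the remote stereocentre alone.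

Step 5
Reactants: 7 4-bromo-2-[(3S)-4-(benzyloxy)-3-methylbutyl]-1-methoxybenzene
Product: 8 2-Ar-4,4,5,5-tetramethyl-1,3,2-dioxaborolane
Conditions: B2pin2 (1.2 equiv), PdCl2(dppf) (3 mol %), KOAc (3 equiv), 1,4-dioxane, 85 °C
Reagents that add atoms: bis(pinacolato)diboron, CC1(C)OB(OC1(C)C)B1OC(C)(C)C(C)(C)O1
Why: Miyaura borylation of an aryl bromide under the weak base KOAc tolerates both ethers and avoids homocoupling.

Step 6
Reactants: 9 5-hydroxy-2-(hydroxymethyl)-4H-pyran-4-one (kojic acid)
Product: 10 2-(chloromethyl)-5-hydroxy-4H-pyran-4-one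
Conditions: SOCl2 (neat), rt
Reagents that add atoms: thionyl chloride, O=S(Cl)Cl
Why: Chlorodehydroxylation of the primary, allylic-type alcohol with thionyl chloride; the enolic 5-hydroxyl does not give a stable chloride and returns unchanged.

Step 7
Reactants: 10 2-(chloromethyl)-5-hydroxy-4H-pyran-4-one
Product: 11 5-hydroxy-2-methyl-4H-pyran-4-one (allomaltol)
Conditions: Zn dust, conc. HCl, H2O, 70 °C
Reagents that add atoms: none
Why: Zinc/acid reductive dechlorination of the activated carbon–chlorine bond turns the hydroxymethyl carbon into the methyl group that becomes C8.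

Step 8
Reactants: 11 5-hydroxy-2-methyl-4H-pyran-4-one
Product: 12 2-bromo-3-hydroxy-6-methyl-4H-pyran-4-one
Conditions: NBS (1.05 equiv), MeCN, dark, 0 °C to rt
Reagents that add atoms: N-bromosuccinimide, O=C1CCC(=O)N1Br
Why: Electrophilic bromination is directed by the enolic hydroxyl to the adjacent ring CH next to O1, the position at which kojic acid derivatives are halogenated and aminomethylated, and exclusion of light suppresses radical attack on the methyl group.

Step 9
Reactants: 12 2-bromo-3-hydroxy-6-methyl-4H-pyran-4-one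
Product: 13 3-(benzyloxy)-2-bromo-6-methyl-4H-pyran-4-one
Conditions: BnBr (1.1 equiv), K2CO3 (1.5 equiv), DMF, 40 °C
Reagents that add atoms: benzyl bromide, BrCc1ccccc1
Why: Williamson etherification of the acidic enol masks the future 3-hydroxyl against the strong bases used later and removes the chelating OH before the palladium step.

Step 10
Reactants: 13 3-(benzyloxy)-2-bromo-6-methyl-4H-pyran-4-one; 8 2-Ar-4,4,5,5-tetramethyl-1,3,2-dioxaborolane
Product: 14 3-(benzyloxy)-2-Ar-6-methyl-4H-pyran-4-one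
Conditions: Pd(PPh3)4 (5 mol %), K2CO3 (2 equiv), 1,4-dioxane/H2O 5:1, 85 °C
Reagents that add atoms: none
Why: Suzuki–Miyaura coupling, in which the bromide of 13 is a vinylogous acyl bromide that undergoes oxidative addition readily, forms the C2–C1' bond.

Step 11
Reactants: 14 3-(benzyloxy)-2-Ar-6-methyl-4H-pyran-4-one; 15 methyl 2-methoxyacetate
Product: 17 3-(benzyloxy)-2-Ar-6-(3-methoxy-2-oxopropyl)-4H-pyran-4-one, via lithium dienolate 16 (not isolated)
Conditions: LiN(SiMe3)2 (2.2 equiv), THF, −78 °C; 15 (1.2 equiv), −78 to −20 °C; then 1 M HCl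
Reagents that add atoms: none
Why: Crossed Claisen acylation of a vinylogous enolate: the base removes a methyl (C8) proton that is γ to the C4 carbonyl through C8a=C4a, dienolate 16 attacks the activated, chelating ester at its exocyclic carbon because this restores the pyranone, and the second equivalent of base holds 17 as its enolate.

Step 12
Reactants: 17 3-(benzyloxy)-2-Ar-6-(3-methoxy-2-oxopropyl)-4H-pyran-4-one
Product: 20 methyl 4-[5-(benzyloxy)-6-Ar-4-oxo-4H-pyran-2-yl]-2-methoxy-3-oxobutanoate, via dilithium dianion 18 (not isolated), via keto acid 19 (not isolated)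
Conditions: LiN(iPr)2 (2.3 equiv), THF, −78 to −30 °C; CO2 (g), −78 °C; 1 M HCl, 0 °C; crude 19, TMSCHN2 (1.05 equiv), PhMe/MeOH 4:1, 0 °C
Reagents that add atoms: carbon dioxide, O=C=O; (trimethylsilyl)diazomethane, C[Si](C)(C)C=[N+]=[N-]
Why: Terminal carboxylation of a 1,3-dicarbonyl-type dianion: the first equivalent of base takes the doubly activated C8 proton and the second the C6 proton, dianion 18 meets CO2 at its less stabilised C6 end to give a carboxylate too weakly acidic to quench unreacted 18, and the cold crude β-keto acid 19 is fixed at once by diazoalkane esterification before it can lose CO2.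

Step 13
Reactants: 20 methyl 4-[5-(benzyloxy)-6-Ar-4-oxo-4H-pyran-2-yl]-2-methoxy-3-oxobutanoate
Product: 22 3-(benzyloxy)-2-Ar-5,7-dihydroxy-6-methoxy-4H-chromen-4-one, via triketone tautomer 21 (not isolated)
Conditions: DBU (2 equiv), 4 Å MS, MeCN (0.01 M), 70 °C; then 1 M HCl
Reagents that add atoms: none
Why: Proposed new method: DBU takes a proton reversibly from C6 or from C8 of 20, and only the C8 anion, whose charge runs through C8a=C4a into the C4 carbonyl, has a way forward: C4a adds to the ester carbonyl C5, methoxide leaves, and triketone 21 enolises twice to arene 22, which is held as its 7-phenoxide, so that aromatisation drives the sequence. The closest known reactions are the base-induced Claisen cyclisations of 3,5,7-triketo esters to acylphloroglucinols and the aldol-type closures of 2-(2-oxoalkyl)-4-pyranones to chromones; an ester closure onto C4a of a 3-alkoxy-2-aryl-4-pyranone has not been described. Ring A closes in the 6-(enolexo)-exo-trig mode and C4a–C5 is the only skeletal bond made. No stereocentre is formed, the labile C6 centre of 20 becomes sp2, and the (S) centre of the side chain lies far from every acidic position. The step needs acylation at C4a rather than at C8, C6 or oxygen and an intact ring C: closure from C8 or from the C7 enolate oxygen would give a four-membered ring, C8 stands trans to C4 across C8a=C4a so that C6 cannot reach the C4 carbonyl, and O1 stays bound in the pyranone, which rules out both a 2-pyranone lactone and the 5,7,8-oxygenated isomer. DBU is too weak to form the unreactive C6,C8-dianion and does not add to ring C, high dilution holds back intermolecular Michael addition, and the methoxide released is quenched at once by the acidic hydroxyls of 22.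

Step 14
Reactants: 22 3-(benzyloxy)-2-Ar-5,7-dihydroxy-6-methoxy-4H-chromen-4-one
Product: 23 3,7-bis(benzyloxy)-2-Ar-5-hydroxy-6-methoxy-4H-chromen-4-one
Conditions: BnBr (1.05 equiv), K2CO3 (1.1 equiv), DMF, rt
Reagents that add atoms: benzyl bromide, BrCc1ccccc1
Why: Selective Williamson etherification: the 7-hydroxyl is the more acidic, free phenol (vinylogous acid of the C4 carbonyl), whereas the 5-hydroxyl is hydrogen-bonded to that carbonyl and flanked by the 6-methoxy group.

Step 15
Reactants: 23 3,7-bis(benzyloxy)-2-Ar-5-hydroxy-6-methoxy-4H-chromen-4-one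
Product: 24 3,7-bis(benzyloxy)-2-Ar-5,6-dimethoxy-4H-chromen-4-one
Conditions: MeI (5 equiv), K2CO3 (3 equiv), DMF, 50 °C
Reagents that add atoms: iodomethane, CI
Why: Williamson O-methylation with excess reagent and mild heating overcomes the chelation of the only remaining hydroxyl, so no selectivity is needed.

Step 16
Reactants: 24 3,7-bis(benzyloxy)-2-Ar-5,6-dimethoxy-4H-chromen-4-one
Product: 25 3,7-dihydroxy-2-{3-[(3S)-4-hydroxy-3-methylbutyl]-4-methoxyphenyl}-5,6-dimethoxy-4H-chromen-4-one
Conditions: H2 (1 atm), Pd/C (10 wt %), EtOAc/MeOH 1:1, rt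
Reagents that add atoms: none
Why: Catalytic hydrogenolysis cleaves the enol, aryl and alkyl benzyl ethers together, while the tetrasubstituted C2=C3 bond of the flavonol, the methyl ethers and the stereocentre are inert under these conditions.

Compound list
1 | methyl (R)-3-hydroxy-2-methylpropanoate | COC(=O)[C@H](C)CO | starting material
2 | methyl (R)-3-(benzyloxy)-2-methylpropanoate | COC(=O)[C@H](C)COCc1ccccc1 | intermediate
3 | (R)-3-(benzyloxy)-2-methylpropanal | O=C[C@H](C)COCc1ccccc1 | intermediate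
4 | (S)-{[(2-methylbut-3-en-1-yl)oxy]methyl}benzene | C=C[C@H](C)COCc1ccccc1 | intermediate
5 | 4-bromo-2-iodo-1-methoxybenzene | COc1ccc(Br)cc1I | starting material
6 | 9-[(3S)-4-(benzyloxy)-3-methylbutyl]-9-borabicyclo[3.3.1]nonane | B1(CC[C@H](C)COCc2ccccc2)C2CCCC1CCC2 | intermediate
7 | 4-bromo-2-[(3S)-4-(benzyloxy)-3-methylbutyl]-1-methoxybenzene | COc1ccc(Br)cc1CC[C@H](C)COCc1ccccc1 | intermediate
8 | 2-{3-[(3S)-4-(benzyloxy)-3-methylbutyl]-4-methoxyphenyl}-4,4,5,5-tetramethyl-1,3,2-dioxaborolane | COc1ccc(B2OC(C)(C)C(C)(C)O2)cc1CC[C@H](C)COCc1ccccc1 | intermediate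
9 | 5-hydroxy-2-(hydroxymethyl)-4H-pyran-4-one (kojic acid) | OCc1cc(=O)c(O)co1 | starting material
10 | 2-(chloromethyl)-5-hydroxy-4H-pyran-4-one | ClCc1cc(=O)c(O)co1 | intermediate
11 | 5-hydroxy-2-methyl-4H-pyran-4-one | Cc1cc(=O)c(O)co1 | intermediate
12 | 2-bromo-3-hydroxy-6-methyl-4H-pyran-4-one | Cc1cc(=O)c(O)c(Br)o1 | intermediate
13 | 3-(benzyloxy)-2-bromo-6-methyl-4H-pyran-4-one | Cc1cc(=O)c(OCc2ccccc2)c(Br)o1 | intermediate
14 | 3-(benzyloxy)-2-{3-[(3S)-4-(benzyloxy)-3-methylbutyl]-4-methoxyphenyl}-6-methyl-4H-pyran-4-one | Cc1cc(=O)c(OCc2ccccc2)c(-c2ccc(OC)c(CC[C@H](C)COCc3ccccc3)c2)o1 | intermediate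
15 | methyl 2-methoxyacetate | COCC(=O)OC | starting material
16 | lithium 3-(benzyloxy)-2-{3-[(3S)-4-(benzyloxy)-3-methylbutyl]-4-methoxyphenyl}-6-methylidene-6H-pyran-4-olate | [Li+].C=C1C=C([O-])C(OCc2ccccc2)=C(-c2ccc(OC)c(CC[C@H](C)COCc3ccccc3)c2)O1 | intermediate
17 | 3-(benzyloxy)-2-{3-[(3S)-4-(benzyloxy)-3-methylbutyl]-4-methoxyphenyl}-6-(3-methoxy-2-oxopropyl)-4H-pyran-4-one | COCC(=O)Cc1cc(=O)c(OCc2ccccc2)c(-c2ccc(OC)c(CC[C@H](C)COCc3ccccc3)c2)o1 | intermediate
18 | dilithium bis-enolate of 17 (C6=C7–O⁻ and C8=C8a–C4a=C4–O⁻) | [Li+].[Li+].COC=C([O-])C=C1C=C([O-])C(OCc2ccccc2)=C(-c2ccc(OC)c(CC[C@H](C)COCc3ccccc3)c2)O1 | intermediate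
19 | 4-[5-(benzyloxy)-6-{3-[(3S)-4-(benzyloxy)-3-methylbutyl]-4-methoxyphenyl}-4-oxo-4H-pyran-2-yl]-2-methoxy-3-oxobutanoic acid | COC(C(=O)O)C(=O)Cc1cc(=O)c(OCc2ccccc2)c(-c2ccc(OC)c(CC[C@H](C)COCc3ccccc3)c2)o1 | intermediate
20 | methyl 4-[5-(benzyloxy)-6-{3-[(3S)-4-(benzyloxy)-3-methylbutyl]-4-methoxyphenyl}-4-oxo-4H-pyran-2-yl]-2-methoxy-3-oxobutanoate | COC(=O)C(OC)C(=O)Cc1cc(=O)c(OCc2ccccc2)c(-c2ccc(OC)c(CC[C@H](C)COCc3ccccc3)c2)o1 | intermediate
21 | 3-(benzyloxy)-2-{3-[(3S)-4-(benzyloxy)-3-methylbutyl]-4-methoxyphenyl}-6-methoxy-4H-chromene-4,5,7(4aH,6H)-trione | COC1C(=O)C=C2OC(-c3ccc(OC)c(CC[C@H](C)COCc4ccccc4)c3)=C(OCc3ccccc3)C(=O)C2C1=O | intermediate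
22 | 3-(benzyloxy)-2-{3-[(3S)-4-(benzyloxy)-3-methylbutyl]-4-methoxyphenyl}-5,7-dihydroxy-6-methoxy-4H-chromen-4-one | COc1ccc(-c2oc3cc(O)c(OC)c(O)c3c(=O)c2OCc2ccccc2)cc1CC[C@H](C)COCc1ccccc1 | intermediate
23 | 3,7-bis(benzyloxy)-2-{3-[(3S)-4-(benzyloxy)-3-methylbutyl]-4-methoxyphenyl}-5-hydroxy-6-methoxy-4H-chromen-4-one | COc1ccc(-c2oc3cc(OCc4ccccc4)c(OC)c(O)c3c(=O)c2OCc2ccccc2)cc1CC[C@H](C)COCc1ccccc1 | intermediate
24 | 3,7-bis(benzyloxy)-2-{3-[(3S)-4-(benzyloxy)-3-methylbutyl]-4-methoxyphenyl}-5,6-dimethoxy-4H-chromen-4-one | COc1ccc(-c2oc3cc(OCc4ccccc4)c(OC)c(OC)c3c(=O)c2OCc2ccccc2)cc1CC[C@H](C)COCc1ccccc1 | intermediate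
25 | 3,7-dihydroxy-2-{3-[(3S)-4-hydroxy-3-methylbutyl]-4-methoxyphenyl}-5,6-dimethoxy-4H-chromen-4-one | COc1ccc(-c2oc3cc(O)c(OC)c(OC)c3c(=O)c2O)cc1CC[C@H](C)CO | target

Total step count: 16. Longest linear sequence: 12 steps (steps 1–5 and 10–16, from 1).

Steps most likely to fail

**Step 13.**
- What may go wrong: the ester may stay locked as its C6 enolate and C4a may be too weak a nucleophile. The substrate would then be lost to intermolecular Michael addition onto ring C, to methoxide-induced opening of the pyranone, or to hydrolysis and decarboxylation by traces of water.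
- Fallback: known chemistry only, with ring A brought in ready-made and ring C closed last. It sets out from 7 and comes back to the route at 25.
- Bromine–lithium exchange on 7 (n-BuLi, THF, −78 °C) and quenching with DMF should give 3-[(3S)-4-(benzyloxy)-3-methylbutyl]-4-methoxybenzaldehyde F1.
- Commercial 1-(2,4-dihydroxy-6-methoxyphenyl)ethan-1-one is benzylated at its unchelated 4-hydroxyl (BnBr, K2CO3, acetone) to 1-[4-(benzyloxy)-2-hydroxy-6-methoxyphenyl]ethan-1-one F2.
- Elbs persulfate oxidation (K2S2O8, aq KOH) para to the phenol gives potassium 3-acetyl-6-(benzyloxy)-4-hydroxy-2-methoxyphenyl sulfate F3. Dilute HCl hydrolyses it to 1-[4-(benzyloxy)-3,6-dihydroxy-2-methoxyphenyl]ethan-1-one F4.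
- One equivalent of MeI with K2CO3 methylates the unchelated hydroxyl to 1-[4-(benzyloxy)-6-hydroxy-2,3-dimethoxyphenyl]ethan-1-one F5.
- Claisen–Schmidt condensation of F1 with F5 (KOH, EtOH) gives the (E)-chalcone F6. Oxidative cyclisation (cat. I2, DMSO, 120 °C) then gives the 5,6-dimethoxy-7-benzyloxyflavone F7.
- Dimethyldioxirane (acetone/CH2Cl2, 0 °C) gives the 2,3-epoxide F8, which opens with cat. TsOH to the flavonol F9. This route to the flavonol is preferred to alkaline peroxide, which tends to divert 6'-methoxychalcones to aurones.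
- Hydrogenolysis of the two benzyl ethers of F9 (H2, Pd/C) gives 25.

**Step 12.**
- What may go wrong: the second deprotonation may be incomplete. The base may attack the benzylic OCH2 of the enol benzyl ether, with Wittig rearrangement. The keto acid may lose CO2 before esterification, or the diazoalkane may methylate the enol.
- Fallback: the chain carbon nucleophile becomes a malonate half-ester, so no dianion is needed. It sets out from 14, bypasses 17, and comes back at 20.
- 14 is deprotonated with LiN(SiMe3)2 (THF, −78 °C) and quenched with CO2 to give [5-(benzyloxy)-6-Ar-4-oxo-4H-pyran-2-yl]acetic acid F10.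
- Carbonyldiimidazole (THF, rt) converts F10 into the acyl imidazolide F11.
- Commercial dimethyl 2-methoxymalonate is half-saponified (KOH 1 equiv, MeOH) to potassium 2,3-dimethoxy-3-oxopropanoate F12.
- F12 with MgCl2 and Et3N in MeCN is acylated by F11 with loss of CO2 (Masamune–Brooks-type decarboxylative Claisen condensation) to give 20.

**Step 11.**
- What may go wrong: proton transfer from ester 15 or from product to dienolate 16 may stall conversion. The methoxyacetate may self-condense, or acylation may occur on oxygen.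
- Fallback: aldol addition followed by oxidation instead of acylation. It sets out from 14 and comes back at 17.
- 14 is deprotonated with LiN(SiMe3)2 (1.1 equiv, THF, −78 °C) and treated with methoxyacetaldehyde, and the mixture is quenched cold to avoid dehydration. This gives 3-(benzyloxy)-2-Ar-6-(2-hydroxy-3-methoxypropyl)-4H-pyran-4-one F13.
- Dess–Martin periodinane (CH2Cl2, rt) oxidises F13 to 17.

Further compounds
F1 | step 13 | 3-[(3S)-4-(benzyloxy)-3-methylbutyl]-4-methoxybenzaldehyde | COc1ccc(C=O)cc1CC[C@H](C)COCc1ccccc1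
F2 | step 13 | 1-[4-(benzyloxy)-2-hydroxy-6-methoxyphenyl]ethan-1-one | CC(=O)c1c(O)cc(OCc2ccccc2)cc1OC
F3 | step 13 | potassium 3-acetyl-6-(benzyloxy)-4-hydroxy-2-methoxyphenyl sulfate | CC(=O)c1c(O)cc(OCc2ccccc2)c(OS(=O)(=O)[O-])c1OC.[K+]
F4 | step 13 | 1-[4-(benzyloxy)-3,6-dihydroxy-2-methoxyphenyl]ethan-1-one | CC(=O)c1c(O)cc(OCc2ccccc2)c(O)c1OC
F5 | step 13 | 1-[4-(benzyloxy)-6-hydroxy-2,3-dimethoxyphenyl]ethan-1-one | CC(=O)c1c(O)cc(OCc2ccccc2)c(OC)c1OC
F6 | step 13 | (E)-1-[4-(benzyloxy)-6-hydroxy-2,3-dimethoxyphenyl]-3-{3-[(3S)-4-(benzyloxy)-3-methylbutyl]-4-methoxyphenyl}prop-2-en-1-one | COc1ccc(/C=C/C(=O)c2c(O)cc(OCc3ccccc3)c(OC)c2OC)cc1CC[C@H](C)COCc1ccccc1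
F7 | step 13 | 7-(benzyloxy)-2-{3-[(3S)-4-(benzyloxy)-3-methylbutyl]-4-methoxyphenyl}-5,6-dimethoxy-4H-chromen-4-one | COc1ccc(-c2cc(=O)c3c(OC)c(OC)c(OCc4ccccc4)cc3o2)cc1CC[C@H](C)COCc1ccccc1
F8 | step 13 | 2,3-epoxide of F7 (both epoxide diastereomers) | COc1ccc(C23OC2C(=O)c2c(OC)c(OC)c(OCc4ccccc4)cc2O3)cc1CC[C@H](C)COCc1ccccc1
F9 | step 13 | 7-(benzyloxy)-2-{3-[(3S)-4-(benzyloxy)-3-methylbutyl]-4-methoxyphenyl}-3-hydroxy-5,6-dimethoxy-4H-chromen-4-one | COc1ccc(-c2oc3cc(OCc4ccccc4)c(OC)c(OC)c3c(=O)c2O)cc1CC[C@H](C)COCc1ccccc1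
F10 | step 12 | [5-(benzyloxy)-6-{3-[(3S)-4-(benzyloxy)-3-methylbutyl]-4-methoxyphenyl}-4-oxo-4H-pyran-2-yl]acetic acid | OC(=O)Cc1cc(=O)c(OCc2ccccc2)c(-c2ccc(OC)c(CC[C@H](C)COCc3ccccc3)c2)o1
F11 | step 12 | 3-(benzyloxy)-2-{3-[(3S)-4-(benzyloxy)-3-methylbutyl]-4-methoxyphenyl}-6-[2-(1H-imidazol-1-yl)-2-oxoethyl]-4H-pyran-4-one | O=C(Cc1cc(=O)c(OCc2ccccc2)c(-c2ccc(OC)c(CC[C@H](C)COCc3ccccc3)c2)o1)n1ccnc1
F12 | step 12 | potassium 2,3-dimethoxy-3-oxopropanoate | COC(C(=O)OC)C(=O)[O-].[K+]
F13 | step 11 | 3-(benzyloxy)-2-{3-[(3S)-4-(benzyloxy)-3-methylbutyl]-4-methoxyphenyl}-6-(2-hydroxy-3-methoxypropyl)-4H-pyran-4-one (both carbinol epimers) | COCC(O)Cc1cc(=O)c(OCc2ccccc2)c(-c2ccc(OC)c(CC[C@H](C)COCc3ccccc3)c2)o1
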